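**Assumption (chemistry):** racemic allethrolone and potassium (Z)-crotyltrifluoroborate are treated as catalogue compounds. Guaiane numbering is used throughout: ring A = cyclopentene C1–C5, ring B = seven-membered ring C1, C5–C10, C11 = carbinol carbon on C7.

## Retrosynthetic overview

1. Target ⇐ C3 carbinol oxidation, C11 acetylation, C8 angeloylation and C6 ketone reduction on a bicyclic 6-oxo-8,11-diol; the 6-OH is set on the ring by hydride attack anti to the C7 side chain.
2. Ring B is closed across C7–C8 by a SmI2-triggered oxirane-opening/aldol cascade of a ring A precursor carrying a C5 acyl oxirane (C6 ketone, C7–C11 epoxide) and a C8 aldehyde.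
3. Enabling feature: C7 is the one carbon of ring B flanked by three oxygen-bearing carbons (C6, C8, C11). With C6 at the ketone level, C7 is the α-carbon of a β,β′-dihydroxy ketone, so C7–C8 is an aldol bond and the C11 oxygen can be stored as the C7–C11 oxirane that generates the enolate.
4. Ring A comes from (R)-allethrolone: C1 and C10 by (Z)-crotylboration of the ring ketone anti to the C3 silyl ether; the allyl group is cut back to the C6 aldehyde and rebuilt into the acyl oxirane.
5. Order of ring formation: ring A (purchased), then ring B (step 13).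

Key step: step 13

## Route

Step 1
Reactants: 1 (±)-allethrolone
Product: 2 (R)-allethrolone acetate
Conditions: Amano lipase PS (Burkholderia cepacia), vinyl acetate, t-BuOMe, 30 °C, stopped just short of half conversion; chromatography
Reagents that add atoms: vinyl acetate, CC(=O)OC=C
Why: Lipase-catalysed kinetic resolution by transesterification, in which the (R)-alcohol (ring sp2 carbon as large, CH2 as medium substituent in the Kazlauskas model) should be acylated and is separated from the unreacted (S)-alcohol.

Step 2
Reactants: 2 (R)-allethrolone acetate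
Product: 3 (R)-allethrolone
Conditions: Amano lipase PS, pH 7 phosphate buffer/acetone, 25 °C
Reagents that add atoms: none
Why: Enzymatic ester hydrolysis at neutral pH frees the carbinol without the base-induced β-elimination typical of 4-acyloxycyclopentenones, and a second pass through the (R)-selective enzyme should raise the enantiomeric purity.

Step 3
Reactants: 3 (R)-allethrolone
Product: 4 TBS ether of (R)-allethrolone
Conditions: TBSCl, imidazole, DMF, 0 °C → rt
Reagents that add atoms: tert-butyldimethylsilyl chloride, CC(C)(C)[Si](C)(C)Cl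
Why: Standard silylation of a secondary allylic alcohol; the bulky C3 silyl ether later steers the addition to C1 and masks the future C3 ketone.

Step 4
Reactants: 4 TBS ether of (R)-allethrolone
Product: 5 (E)-propenyl dienone
Conditions: RuHCl(CO)(PPh3)3 (cat.), toluene, 80 °C
Reagents that add atoms: none
Why: Ruthenium hydride alkene isomerisation (hydrometallation/β-hydride elimination) moves the allyl double bond one position into conjugation with the ring alkene, which is the thermodynamic sink; the E/Z ratio is irrelevant because this bond is cleaved in step 8.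

Step 5
Reactants: 5 (E)-propenyl dienone; 6 potassium (Z)-crotyltrifluoroborate
Product: 7 tertiary homoallylic alcohol (1R,10S)
Conditions: BF3·OEt2, CH2Cl2, −78 °C; cold aq. NaHCO3
Reagents that add atoms: potassium (Z)-crotyltrifluoroborate (6), [K+].C/C=C\C[B-](F)(F)F
Why: Ketone crotylboration through the crotyldifluoroborane in a closed chair transition state: boron binds the carbonyl lone pair anti to the substituted C5 (C2 axial, C5 equatorial), the Z-methyl is axial, and attack anti to the C3 silyl ether should give C1 (R) and C10 (S) with OH and CH3 in the relationship of the target.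

Step 6
Reactants: 7 tertiary homoallylic alcohol
Product: 8 C1 triethylsilyl ether
Conditions: TESOTf, 2,6-lutidine, CH2Cl2, −78 → 0 °C
Reagents that add atoms: triethylsilyl triflate, CC[Si](CC)(CC)OS(=O)(=O)C(F)(F)F
Why: Silyl triflate silylation of a hindered tertiary alcohol; this blocks later lactol formation with C8, removes the only protic group before the SmI2 step, and places a bulky group on one face of the future ring B.

Step 7
Reactants: 8 C1 triethylsilyl ether
Product: 10 primary alcohol (C8 OH), via alkylborane 9 (not isolated)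
Conditions: 9-BBN, THF, 0 °C → rt; then aq. NaOH, H2O2, 0 °C
Reagents that add atoms: 9-BBN, B1C2CCCC1CCC2 (stays in 9 only); hydrogen peroxide, OO
Why: Anti-Markovnikov hydroboration–oxidation; 9-BBN should select the monosubstituted vinyl group over the di- and tetrasubstituted alkenes of the conjugated diene.

Step 8
Reactants: 10 primary alcohol
Product: 12 hydroxy enal (C6 aldehyde), via vicinal diol 11 (not isolated)
Conditions: OsO4 (cat.), NaIO4, 2,6-lutidine, dioxane/H2O, rt
Reagents that add atoms: OsO4, O=[Os](=O)(=O)=O (two oxygens into 11, one retained in 12)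
Why: Lemieux–Johnson cleavage; osmylation should occur at the accessible 1,2-disubstituted C6=C7 bond and not at the hindered tetrasubstituted ring alkene, and periodate cleaves the diol to the ring-conjugated aldehyde.

Step 9
Reactants: 12 hydroxy enal; 13 2-methylprop-1-enylmagnesium bromide
Product: 14 bis-allylic alcohol (both C6 epimers)
Conditions: 13 (2.5 equiv), THF, −78 → 0 °C; aq. NH4Cl
Reagents that add atoms: 2-methylprop-1-enylmagnesium bromide (13), CC(C)=C[Mg]Br
Why: Grignard 1,2-addition to the enal (one equivalent is consumed by the C8 OH); the C6 configuration is not controlled and is erased in step 10.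

Step 10
Reactants: 14 bis-allylic alcohol
Product: 15 cross-conjugated dienone
Conditions: MnO2, CH2Cl2, rt
Reagents that add atoms: none
Why: MnO2 oxidises the doubly allylic secondary alcohol and leaves the saturated primary C8 alcohol untouched.

Step 11
Reactants: 15 cross-conjugated dienone
Product: 16 acyl oxirane (both C7 epimers)
Conditions: 30% H2O2, NaOH, MeOH, 0 °C
Reagents that add atoms: hydrogen peroxide, OO
Why: Weitz–Scheffer nucleophilic epoxidation at the unhindered β,β-dimethyl enone (mesityl oxide type) rather than the ring enone, whose β-carbon C4 is fully substituted; the C7 configuration is lost again in step 13.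

Step 12
Reactants: 16 acyl oxirane
Product: 17 epoxy keto aldehyde
Conditions: Dess–Martin periodinane, NaHCO3, CH2Cl2, 0 °C; used directly
Reagents that add atoms: none
Why: Mild buffered oxidation of the primary alcohol to the aldehyde tolerates the oxirane and both silyl ethers and avoids base, which could trigger aldol side reactions of the aldehyde.

Step 13
Reactants: 17 epoxy keto aldehyde
Product: 19 bicyclic 6-oxo-8,11-diol (7S,8R), via samarium enolate 18 (not isolated)
Conditions: SmI2 (2.2 equiv, 0.1 M in THF, added slowly), THF, −78 °C; pH 7 phosphate buffer at −78 °C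
Reagents that add atoms: SmI2, I[Sm]I (atoms stay in 18 only, none in 19)
Why: Two electrons from SmI2 reduce the C6 ketone, the C7–O bond of the oxirane breaks to leave a trivalent samarium enolate (C6=C7) with the C11 oxygen as samarium alkoxide, and this enolate adds to the C8 aldehyde in a samarium Reformatsky-type aldol (closest precedents: SmI2 reduction of α,β-epoxy ketones to β-hydroxy ketones, and medium-ring aldol closures of samarium enolates from α-halo ketones). Ring B closes in the 7-(enolendo)-exo-trig mode. The C11 alkoxide should hold the enolate in the Z(O) geometry, and the same metal binds the aldehyde oxygen in a chair-like closed transition state in which the tether forces C9 axial, so O8 ends up cis to the C7 side chain (O6, O8 and O11 cap one samarium). On the ring face of the C1 silyl ether this chelate would meet OSiEt3 in a syn-pentane contact with the samarium-bound O6, whereas on the opposite face only the C10 methyl is 1,3 to O8, so closure anti to OSiEt3 (7S,8R) is expected. Chemoselectivity (electron transfer to the epoxy ketone before the aldehyde, aldol before protonation) should follow from the fast fragmentation of the α-oxiranyl ketyl at −78 °C, slow addition of SmI2, and the absence of any OH group in 17.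

Step 14
Reactants: 19 bicyclic 6-oxo-8,11-diol
Product: 20 all-cis 6,8,11-triol (6R)
Conditions: NaBH4, CeCl3·7H2O, MeOH, −78 °C
Reagents that add atoms: none
Why: Luche 1,2-reduction of the hindered enone carbonyl; cerium bound by O6, O8 and O11 on the face of the C7 side chain should leave the opposite face open, so hydride enters anti to the C(CH3)2OH group and gives the 6-OH cis to both neighbours.

Step 15
Reactants: 20 all-cis triol; 21 angelic acid
Product: 22 8-O-angelate
Conditions: 21, 2,4,6-trichlorobenzoyl chloride, Et3N, toluene, rt; then 20, 75 °C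
Reagents that add atoms: angelic acid (21), C/C=C(/C)C(O)=O
Why: Yamaguchi esterification via the mixed anhydride, conditions known to keep the Z geometry of angelates; the 8-OH (next to CH2) should react in preference to the 6-OH (between the C4 methyl-bearing ring alkene and C7) and the tertiary 11-OH.

Step 16
Reactants: 22 8-O-angelate
Product: 23 6-O-triethylsilyl ether
Conditions: TESOTf (1.1 equiv), 2,6-lutidine, CH2Cl2, −78 °C
Reagents that add atoms: triethylsilyl triflate, CC[Si](CC)(CC)OS(=O)(=O)C(F)(F)F
Why: At low temperature the secondary 6-OH should be silylated before the tertiary 11-OH, leaving the latter as the only free hydroxyl.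

Step 17
Reactants: 23 6-O-triethylsilyl ether
Product: 24 11-O-acetate
Conditions: Ac2O, DMAP, Et3N, CH2Cl2, 35 °C
Reagents that add atoms: acetic anhydride, CC(=O)OC(C)=O
Why: DMAP-catalysed (Steglich-type) acetylation of the only free hydroxyl, a dimethylcarbinol; no β-acyloxy ketone is present, so no elimination pathway exists.

Step 18
Reactants: 24 11-O-acetate
Product: 25 1,3,6-triol
Conditions: HF·pyridine, pyridine, THF, 0 °C → rt
Reagents that add atoms: none
Why: Acidic fluoride removes both triethylsilyl groups and the TBS group while leaving the acetate and angelate in place and avoiding base-induced acyl migration between the cis 6- and 8-oxygens.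

Step 19
Reactants: 25 1,3,6-triol
Product: 26 CNP0273287.1 (target)
Conditions: MnO2, CH2Cl2, rt, monitored
Reagents that add atoms: none
Why: MnO2 allylic oxidation should select the accessible ring A carbinol C3 over the 6-OH (buried between the C4 methyl side of the alkene and the C7 quaternary-bearing carbon) and cannot oxidise the tertiary 1-OH, giving the C3 enone.

## Compound list

1 | (±)-allethrolone, rac-4-hydroxy-3-methyl-2-(prop-2-en-1-yl)cyclopent-2-en-1-one | O=C1CC(O)C(C)=C1CC=C | starting material
2 | (R)-allethrolone acetate, (1R)-2-methyl-4-oxo-3-(prop-2-en-1-yl)cyclopent-2-en-1-yl acetate | O=C1C[C@@H](OC(C)=O)C(C)=C1CC=C | intermediate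
3 | (R)-allethrolone, (4R)-4-hydroxy-3-methyl-2-(prop-2-en-1-yl)cyclopent-2-en-1-one | O=C1C[C@@H](O)C(C)=C1CC=C | intermediate
4 | (4R)-4-(tert-butyldimethylsilyloxy)-3-methyl-2-(prop-2-en-1-yl)cyclopent-2-en-1-one | O=C1C[C@@H](O[Si](C)(C)C(C)(C)C)C(C)=C1CC=C | intermediate
5 | (4R)-4-(tert-butyldimethylsilyloxy)-3-methyl-2-[(1E)-prop-1-en-1-yl]cyclopent-2-en-1-one | O=C1C[C@@H](O[Si](C)(C)C(C)(C)C)C(C)=C1/C=C/C | intermediate
6 | potassium (Z)-but-2-en-1-yltrifluoroborate | [K+].C/C=C\C[B-](F)(F)F | starting material
7 | (1R,4R)-1-[(2S)-but-3-en-2-yl]-4-(tert-butyldimethylsilyloxy)-3-methyl-2-[(1E)-prop-1-en-1-yl]cyclopent-2-en-1-ol | C=C[C@H](C)[C@]1(O)C[C@@H](O[Si](C)(C)C(C)(C)C)C(C)=C1/C=C/C | intermediate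
8 | triethylsilyl ether of 7 at the C1 oxygen | C=C[C@H](C)[C@]1(O[Si](CC)(CC)CC)C[C@@H](O[Si](C)(C)C(C)(C)C)C(C)=C1/C=C/C | intermediate
9 | B-alkyl-9-borabicyclo[3.3.1]nonane from 8 (boron on C8) | C1CCC2CCCC(C1)B2CC[C@H](C)[C@]3(O[Si](CC)(CC)CC)C[C@@H](O[Si](C)(C)C(C)(C)C)C(C)=C3/C=C/C | intermediate (not isolated)
10 | primary alcohol: 8 with the vinyl group converted into CH2CH2OH (C9, C8) | OCC[C@H](C)[C@]1(O[Si](CC)(CC)CC)C[C@@H](O[Si](C)(C)C(C)(C)C)C(C)=C1/C=C/C | intermediate
11 | C6,C7 vicinal diol of 10 (mixture of diastereomers at the two new carbinols) | OCC[C@H](C)[C@]1(O[Si](CC)(CC)CC)C[C@@H](O[Si](C)(C)C(C)(C)C)C(C)=C1C(O)C(C)O | intermediate (not isolated)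
12 | hydroxy enal: ring A carbaldehyde (C6 = CHO on C5) with the CH(CH3)CH2CH2OH chain on C1 | OCC[C@H](C)[C@]1(O[Si](CC)(CC)CC)C[C@@H](O[Si](C)(C)C(C)(C)C)C(C)=C1C=O | intermediate
13 | 2-methylprop-1-enylmagnesium bromide | CC(C)=C[Mg]Br | starting material
14 | bis-allylic alcohol: C6 carbinol bearing the 2-methylprop-1-enyl group (C6 epimers) | OCC[C@H](C)[C@]1(O[Si](CC)(CC)CC)C[C@@H](O[Si](C)(C)C(C)(C)C)C(C)=C1C(O)C=C(C)C | intermediate
15 | cross-conjugated dienone: C6 ketone, C7=C11 alkene | OCC[C@H](C)[C@]1(O[Si](CC)(CC)CC)C[C@@H](O[Si](C)(C)C(C)(C)C)C(C)=C1C(=O)C=C(C)C | intermediate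
16 | acyl oxirane: C6 ketone, C7–C11 epoxide (C7 epimers), free C8 alcohol | OCC[C@H](C)[C@]1(O[Si](CC)(CC)CC)C[C@@H](O[Si](C)(C)C(C)(C)C)C(C)=C1C(=O)C2OC2(C)C | intermediate
17 | epoxy keto aldehyde: 16 with C8 as aldehyde | O=CC[C@H](C)[C@]1(O[Si](CC)(CC)CC)C[C@@H](O[Si](C)(C)C(C)(C)C)C(C)=C1C(=O)C2OC2(C)C | intermediate
18 | Z(O) trivalent samarium enolate (C6=C7) with C11 samarium alkoxide | O=CC[C@H](C)[C@]1(O[Si](CC)(CC)CC)C[C@@H](O[Si](C)(C)C(C)(C)C)C(C)=C1/C(O[Sm](I)I)=C/C(C)(C)O[Sm](I)I | intermediate (not isolated)
19 | (1R,3R,7S,8R,10S)-3-(tert-butyldimethylsilyloxy)-8,11-dihydroxy-1-(triethylsilyloxy)guai-4-en-6-one (8-OH, C7 side chain and 10-CH3 cis, trans to 1-OSiEt3) | O[C@@H]1C[C@H](C)[C@]2(O[Si](CC)(CC)CC)C[C@@H](O[Si](C)(C)C(C)(C)C)C(C)=C2C(=O)[C@@H]1C(C)(C)O | intermediate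
20 | (1R,3R,6R,7R,8R,10S)-3-(tert-butyldimethylsilyloxy)-1-(triethylsilyloxy)guai-4-ene-6,8,11-triol (6-OH, C7 side chain, 8-OH all cis) | O[C@@H]1C[C@H](C)[C@]2(O[Si](CC)(CC)CC)C[C@@H](O[Si](C)(C)C(C)(C)C)C(C)=C2[C@H](O)[C@@H]1C(C)(C)O | intermediate
21 | angelic acid, (Z)-2-methylbut-2-enoic acid | C/C=C(/C)C(O)=O | starting material
22 | 8-O-angelate of 20 | C/C=C(/C)C(=O)O[C@@H]1C[C@H](C)[C@]2(O[Si](CC)(CC)CC)C[C@@H](O[Si](C)(C)C(C)(C)C)C(C)=C2[C@H](O)[C@@H]1C(C)(C)O | intermediate
23 | 6-O-triethylsilyl ether of 22 | C/C=C(/C)C(=O)O[C@@H]1C[C@H](C)[C@]2(O[Si](CC)(CC)CC)C[C@@H](O[Si](C)(C)C(C)(C)C)C(C)=C2[C@H](O[Si](CC)(CC)CC)[C@@H]1C(C)(C)O | intermediate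
24 | 11-O-acetate of 23 | C/C=C(/C)C(=O)O[C@@H]1C[C@H](C)[C@]2(O[Si](CC)(CC)CC)C[C@@H](O[Si](C)(C)C(C)(C)C)C(C)=C2[C@H](O[Si](CC)(CC)CC)[C@@H]1C(C)(C)OC(C)=O | intermediate
25 | 11-acetoxy-8-angeloyloxyguai-4-ene-1,3,6-triol (3R; other centres as in the target) | C/C=C(/C)C(=O)O[C@@H]1C[C@H](C)[C@]2(O)C[C@@H](O)C(C)=C2[C@H](O)[C@@H]1C(C)(C)OC(C)=O | intermediate
26 | CNP0273287.1, (1R,6R,7S,8R,10S)-11-acetoxy-8-angeloyloxy-1,6-dihydroxyguai-4-en-3-one | C/C=C(/C)C(=O)O[C@@H]1C[C@H](C)[C@]2(O)CC(=O)C(C)=C2[C@H](O)[C@@H]1C(C)(C)OC(C)=O | target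

## Step count and risks

Total steps: 19. Longest linear sequence: 19 (the route is fully linear from 1).

**Step 13 (key step).** What may go wrong: poor facial selectivity of the aldol closure (the chelate forming on the ring face of the C1 silyl ether), or proton capture by the samarium enolate before the ring closes. Fallback, a relay through the 8-epimer with inversion during esterification: setting out from 17, the product of closure on the other face, the 7,8-bis-epimeric keto diol F1, is equilibrated at C7 (catalytic DBU, CH2Cl2, 0 °C) to the trans-disposed 8-epi keto diol F2, whose C7 side chain then has the target orientation. Luche reduction (NaBH4, CeCl3·7H2O, MeOH, −78 °C) should give the 8-epi triol F3. A Mitsunobu esterification with angelic acid 21 (PPh3, DIAD, toluene, 0 °C → rt) then inverts C8 while installing the ester, and the sequence returns to the route at 22.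

**Step 5.** What may go wrong: poor simple diastereoselection at C10, or sluggish addition to the hindered cross-conjugated ketone. Fallback, reagent-controlled chirality transfer instead of reliance on crotyl geometry: setting out from 5, the allenylzinc reagent made from (R)-but-3-yn-2-yl methanesulfonate (Pd(OAc)2, PPh3, Et2Zn, THF, −20 °C; anti SN2′ palladation, then SE2′ addition anti to the C3 silyl ether) should give the homopropargylic alcohol F4 with C10 fixed by the reagent. Semihydrogenation (H2, Pd/CaCO3 poisoned with Pb(OAc)2, quinoline, EtOAc) returns to the route at 7.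

**Step 15.** What may go wrong: competing acylation of the 6-OH, or acyl migration between the cis 6- and 8-oxygens. Fallback, a change of order so that the C6 carbonyl protects O6: setting out from 19, Yamaguchi esterification of its only secondary hydroxyl with 21 gives the keto angelate F5 (kept at or below room temperature to avoid β-elimination). Luche reduction of F5 then returns to the route at 22.

Further compounds
F1 | step 13 | 7,8-bis-epimer of 19 (8-OH and C7 side chain cis to each other, on the face of 1-OSiEt3) | O[C@H]1C[C@H](C)[C@]2(O[Si](CC)(CC)CC)C[C@@H](O[Si](C)(C)C(C)(C)C)C(C)=C2C(=O)[C@H]1C(C)(C)O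
F2 | step 13 | 8-epimer of 19 (C7 as in 19, 8-OH trans to the side chain) | O[C@H]1C[C@H](C)[C@]2(O[Si](CC)(CC)CC)C[C@@H](O[Si](C)(C)C(C)(C)C)C(C)=C2C(=O)[C@@H]1C(C)(C)O
F3 | step 13 | 8-epimer of 20 | O[C@H]1C[C@H](C)[C@]2(O[Si](CC)(CC)CC)C[C@@H](O[Si](C)(C)C(C)(C)C)C(C)=C2[C@H](O)[C@@H]1C(C)(C)O
F4 | step 5 | (1R,4R)-1-[(2S)-but-3-yn-2-yl]-4-(tert-butyldimethylsilyloxy)-3-methyl-2-[(1E)-prop-1-en-1-yl]cyclopent-2-en-1-ol | C#C[C@H](C)[C@]1(O)C[C@@H](O[Si](C)(C)C(C)(C)C)C(C)=C1/C=C/C
F5 | step 15 | 8-O-angelate of keto diol 19 | C/C=C(/C)C(=O)O[C@@H]1C[C@H](C)[C@]2(O[Si](CC)(CC)CC)C[C@@H](O[Si](C)(C)C(C)(C)C)C(C)=C2C(=O)[C@@H]1C(C)(C)O
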